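**Strategy.** Everything rests on seeing the O2–C3–C4=C5 allyl peroxide unit of the 3,6-dihydro-1,2-dioxine ring, with its oxygens at C3 and C6 in a 1,4-relationship, as the [2,3]-shifted isomer of an allyl hydroperoxide that is far easier to make with stereocontrol. A hydroxyl-directed singlet-oxygen ene reaction of an open-chain (Z)-allylic alcohol first places OOH at C5, next to the C6 carbinol. The key allylperoxyl rearrangement then carries the peroxy group to C3 (new O2–C3 bond) and creates the C4=C5 double bond in one operation, with transfer of chirality. Its precursor is a 5-hydroperoxy-6-hydroxy-3-enoate; oxidation at C6, light-driven E-to-Z isomerisation, ring closure and methanolysis finish the ring.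

Key step: step 5

Remark: open-chain intermediates carry docosanoate numbering (C1 = ester carbon), so C3 and C6 of the chain become C3 and C6 of the ring. It is assumed that the two C6 configurations of the final ketal interconvert in acidic methanol and can be separated by chromatography.

Step 1
Reactants: 1 heptadecanoyl chloride; 2 methyl pent-4-ynoate
Product: 3 methyl 6-oxodocos-4-ynoate
Conditions: PdCl2(PPh3)2 (2 mol%), CuI (4 mol%), Et3N (1.2 equiv), THF, 20 °C
Reagents that add atoms: none
Why: Acyl Sonogashira coupling, in which oxidative addition of the acid chloride to zerovalent palladium formed in situ, transmetalation of the copper acetylide of 2 and reductive elimination should give the ynone without touching the ester, and no stereocentre is formed.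

Step 2
Reactants: 3 methyl 6-oxodocos-4-ynoate
Product: 4 methyl (6S)-6-hydroxydocos-4-ynoate
Conditions: Ru[(S,S)-TsDPEN](p-cymene) (1 mol%, base-free 16-electron amido complex), i-PrOH, 25 °C
Reagents that add atoms: none
Why: Noyori asymmetric transfer hydrogenation of an alkynyl ketone, in which the alkynyl group takes the place of the aryl group in the usual bifunctional hydride/proton transfer model so that the (S,S)-ligand should give the (6S)-carbinol, the base-free complex sparing the ester and the ynone.

Step 3
Reactants: 4 methyl (6S)-6-hydroxydocos-4-ynoate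
Product: 5 methyl (4Z,6S)-6-hydroxydocos-4-enoate
Conditions: H2 (1 atm), Pd/CaCO3 poisoned with Pb(OAc)2 (Lindlar catalyst), quinoline, EtOAc, 20 °C
Reagents that add atoms: none
Why: Lindlar semihydrogenation, in which syn delivery of hydrogen on the poisoned palladium surface should give the Z-alkene and stop there, leaving C6 untouched.

Step 4
Reactants: 5 methyl (4Z,6S)-6-hydroxydocos-4-enoate
Product: 6 methyl (3E,5S,6S)-5-hydroperoxy-6-hydroxydocos-3-enoate
Conditions: O2, tetraphenylporphyrin (cat.), visible light, CCl4, −10 °C
Reagents that add atoms: dioxygen (reacting as singlet oxygen), O=O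
Why: Schenck ene reaction directed by the allylic hydroxyl, in which 1,3-allylic strain of the Z-alkene holds the C6–H bond in the alkene plane and the hydroxyl group hydrogen-bonds the incoming oxygen on the face it occupies, so that oxygen should bond to C5 syn to OH (threo, new 5S centre), the hydrogen is taken from C3 rather than C6, and the new C3=C4 bond is E.

Step 5
Reactants: 6 methyl (3E,5S,6S)-5-hydroperoxy-6-hydroxydocos-3-enoate
Product: 7 methyl (3S,4E,6S)-3-hydroperoxy-6-hydroxydocos-4-enoate
Conditions: di-tert-butyl hyponitrite (10 mol%), C6H6 (dilute), O2 atmosphere, 40 °C; chromatography, recovered 6 resubmitted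
Reagents that add atoms: none
Why: tert-Butoxyl radicals from the hyponitrite abstract the OO–H hydrogen of 6, and the allylperoxyl radical undergoes the [2,3] allylperoxyl shift (Schenck rearrangement, the closest known reaction type being the radical isomerisation of allylic hydroperoxides of unsaturated fatty esters): the terminal oxygen bonds to C3 while the C5–O bond breaks and the double bond moves from C3=C4 to C4=C5, hydrogen transfer from a further molecule of 6 carrying the chain. No ring is closed; the shift passes through a five-membered, envelope-like cyclic transition structure (O–O–C5–C4–C3). The new C3 stereocentre is controlled by the C5 stereocentre that is consumed: the shift is suprafacial, so oxygen arrives at C3 on the face it leaves at C5, and with the C6 carbinol chain outside the allyl unit (hydrogen inside, least allylic strain) the (5S)-hydroperoxide should give the (3S)-hydroperoxide with an E C4=C5 bond. The step needs fidelity of this chirality transfer, secured by a non-polar solvent under oxygen so that the peroxyl radical does not dissociate and recombine at random, and site selectivity, secured because the allyl unit C3–C4–C5 offers the peroxy group only one other terminus. The two allyl hydroperoxides are close in energy, so an equilibrium mixture is expected, from which 7 is separated and 6 returned to the reaction. The C6 carbinol is a spectator, keeps its configuration and makes any material of the wrong C3 configuration a diastereomer that chromatography removes.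

Step 6
Reactants: 7 methyl (3S,4E,6S)-3-hydroperoxy-6-hydroxydocos-4-enoate
Product: 8 methyl (3S,4E,6S)-6-hydroxy-3-[(2-methoxypropan-2-yl)peroxy]docos-4-enoate
Conditions: 2-methoxypropene (1.1 equiv), PPTS (cat.), CH2Cl2, −20 °C
Reagents that add atoms: 2-methoxypropene, COC(C)=C
Why: Acid-catalysed addition of the O–H bond across the enol ether (peroxyketal formation), in which the hydroperoxide, more acidic and more nucleophilic (alpha effect) than the secondary alcohol, should capture the 2-methoxyprop-2-yl cation first when one equivalent is used cold, no stereocentre being touched.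

Step 7
Reactants: 8 methyl (3S,4E,6S)-6-hydroxy-3-[(2-methoxypropan-2-yl)peroxy]docos-4-enoate
Product: 9 methyl (3S,4E)-3-[(2-methoxypropan-2-yl)peroxy]-6-oxodocos-4-enoate
Conditions: IBX (1.5 equiv), DMSO, 20 °C
Reagents that add atoms: none
Why: IBX oxidation (ligand exchange at hypervalent iodine, then loss of the carbinol hydrogen) should turn the allylic alcohol into the E-enone under neutral, base-free conditions that leave the peroxyketal and the base-sensitive beta-peroxy ester alone, the C6 stereocentre being removed once its work is done.

Step 8
Reactants: 9 methyl (3S,4E)-3-[(2-methoxypropan-2-yl)peroxy]-6-oxodocos-4-enoate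
Product: 13 methyl 2-[(3S,6R)-6-hexadecyl-6-methoxy-3,6-dihydro-1,2-dioxin-3-yl]acetate, via E-hydroperoxy enone 10 (not isolated), via Z-hydroperoxy enone 11 (not isolated), via dioxinol 12 (not isolated)
Conditions: p-TsOH·H2O (5 mol%), MeOH, 0 °C in the dark, then hν (350 nm, Pyrex), 0 °C; chromatography, remaining ketal fraction resubmitted to p-TsOH/MeOH
Reagents that add atoms: methanol, CO
Why: Acetal exchange with methanol frees the hydroperoxide (10), n→π* excitation equilibrates the E- and Z-enones, only the Z-isomer 11 can reach the ketone with its OOH group and is drained as the cyclic peroxyhemiketal 12 (6-exo-trig addition of the hydroperoxide to the C=O group), and acid-catalysed ionisation of 12 to the ring peroxycarbenium ion followed by capture by methanol gives the ketal, in which C3 is untouched and C6 is set reversibly under thermodynamic control through that same ion: the (6R)-ketal carries OMe pseudo-axial (anomeric effect), the hexadecyl chain pseudo-equatorial and the C3 side chain pseudo-axial, a position that meets no syn-axial hydrogen because O1 and C5 bear none, so it should hold a workable share of the equilibrium, from which it is taken by chromatography while the remaining ketal is returned to acidic methanol.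

**Compound list**

1 | heptadecanoyl chloride | CCCCCCCCCCCCCCCCC(=O)Cl | starting material
2 | methyl pent-4-ynoate | C#CCCC(=O)OC | starting material
3 | methyl 6-oxodocos-4-ynoate | CCCCCCCCCCCCCCCCC(=O)C#CCCC(=O)OC | intermediate
4 | methyl (6S)-6-hydroxydocos-4-ynoate | CCCCCCCCCCCCCCCC[C@H](O)C#CCCC(=O)OC | intermediate
5 | methyl (4Z,6S)-6-hydroxydocos-4-enoate | CCCCCCCCCCCCCCCC[C@H](O)/C=C\CCC(=O)OC | intermediate
6 | methyl (3E,5S,6S)-5-hydroperoxy-6-hydroxydocos-3-enoate | CCCCCCCCCCCCCCCC[C@H](O)[C@@H](OO)/C=C/CC(=O)OC | intermediate
7 | methyl (3S,4E,6S)-3-hydroperoxy-6-hydroxydocos-4-enoate | CCCCCCCCCCCCCCCC[C@H](O)/C=C/[C@@H](OO)CC(=O)OC | intermediate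
8 | methyl (3S,4E,6S)-6-hydroxy-3-[(2-methoxypropan-2-yl)peroxy]docos-4-enoate | CCCCCCCCCCCCCCCC[C@H](O)/C=C/[C@@H](OOC(C)(C)OC)CC(=O)OC | intermediate
9 | methyl (3S,4E)-3-[(2-methoxypropan-2-yl)peroxy]-6-oxodocos-4-enoate | CCCCCCCCCCCCCCCCC(=O)/C=C/[C@@H](OOC(C)(C)OC)CC(=O)OC | intermediate
10 | methyl (3S,4E)-3-hydroperoxy-6-oxodocos-4-enoate (E-hydroperoxy enone) | CCCCCCCCCCCCCCCCC(=O)/C=C/[C@@H](OO)CC(=O)OC | intermediate
11 | methyl (3S,4Z)-3-hydroperoxy-6-oxodocos-4-enoate (Z-hydroperoxy enone) | CCCCCCCCCCCCCCCCC(=O)/C=C\[C@@H](OO)CC(=O)OC | intermediate
12 | methyl 2-[(3S)-6-hexadecyl-6-hydroxy-3,6-dihydro-1,2-dioxin-3-yl]acetate (dioxinol, both C6 anomers) | CCCCCCCCCCCCCCCCC1(O)C=C[C@H](CC(=O)OC)OO1 | intermediate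
13 | methyl 2-[(3S,6R)-6-hexadecyl-6-methoxy-3,6-dihydro-1,2-dioxin-3-yl]acetate | CCCCCCCCCCCCCCCC[C@]1(OC)C=C[C@H](CC(=O)OC)OO1 | target

**Step count and risks**

Total step count: 8. Longest linear sequence: 8 steps (from 1).

Steps most likely to fail:

Step 5. What may go wrong: the allylperoxyl radical may dissociate into an allyl radical and oxygen and recombine without memory of configuration (erosion of the C3 centre), or the hydrogen bond between the vicinal OH and OOH groups may hold the equilibrium on the side of 6. The fallback sets out from 6 and comes back at 8. It moves the shift to a substrate whose C6 hydroxyl is masked, so that loss of the hydrogen bond and steric relief, not two hydroperoxides of like energy, decide the equilibrium; the later chemoselective perketalisation is then no longer needed. 6 is silylated on both oxygens (TBSOTf, 2,6-lutidine, CH2Cl2, −78 °C) to methyl (3E,5S,6S)-6-[(tert-butyldimethylsilyl)oxy]-5-[(tert-butyldimethylsilyl)peroxy]docos-3-enoate F1. The labile silyl peroxide alone is cleaved (PPTS cat., MeOH, 0 °C) to methyl (3E,5S,6S)-6-[(tert-butyldimethylsilyl)oxy]-5-hydroperoxydocos-3-enoate F2. The radical-chain conditions of step 5 should then move the peroxy group away from the crowded C5 position, with the same suprafacial course, to methyl (3S,4E,6S)-6-[(tert-butyldimethylsilyl)oxy]-3-hydroperoxydocos-4-enoate F3. The hydroperoxide is capped with 2-methoxypropene (PPTS cat., CH2Cl2, 0 °C) to methyl (3S,4E,6S)-6-[(tert-butyldimethylsilyl)oxy]-3-[(2-methoxypropan-2-yl)peroxy]docos-4-enoate F4. The silyl ether is removed under near-neutral conditions (TBAF buffered with AcOH, THF, 0 °C), which returns 8.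

Step 8. What may go wrong: the excited Z-enone may enolise through its C3 hydrogen (loss of the C3 centre), the free hydroperoxy enone may be consumed by acid before it has isomerised, or the ketal equilibrium at C6 may rest largely on the wrong side (poor selectivity in the capture of the peroxycarbenium ion by methanol). The fallback sets out from 9 and comes back at 13; the events are separated and the ketal is made by O-alkylation instead of acetal exchange. 9 is hydrolysed (AcOH/THF/H2O, 20 °C) and 10 is isolated. 10 is irradiated (350 nm) in MeCN without acid, so that 11 closes to the dioxinol 12, which is isolated. The hemiketal hydroxyl of 12 is then methylated (MeOTf, 2,6-di-tert-butyl-4-methylpyridine, CH2Cl2, −20 °C). This forms the O–CH3 bond instead of the C6–O bond, so the C6 configuration follows the population of the rapidly interconverting hemiketal anomers rather than the ketal equilibrium. Material of the opposite C6 configuration, methyl 2-[(3S,6S)-6-hexadecyl-6-methoxy-3,6-dihydro-1,2-dioxin-3-yl]acetate F5, is separated and re-ionised (p-TsOH cat., MeOH, 0 °C), which restores the ketal equilibrium and delivers further 13.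

Step 6. What may go wrong: loss of chemoselectivity, the allylic alcohol being ketalised together with or instead of the hydroperoxide. The fallback sets out from 7 and comes back at 8. Both groups are capped with excess 2-methoxypropene (PPTS cat., CH2Cl2, 0 °C) to give methyl (3S,4E,6S)-6-[(2-methoxypropan-2-yl)oxy]-3-[(2-methoxypropan-2-yl)peroxy]docos-4-enoate F6. The more acid-labile alkyl ketal is then removed alone by brief methanolysis (PPTS cat., MeOH, −20 °C), the peroxyketal being the slower to ionise, which returns 8.

Further compounds
F1 | step 5 | methyl (3E,5S,6S)-6-[(tert-butyldimethylsilyl)oxy]-5-[(tert-butyldimethylsilyl)peroxy]docos-3-enoate | CCCCCCCCCCCCCCCC[C@H](O[Si](C)(C)C(C)(C)C)[C@@H](OO[Si](C)(C)C(C)(C)C)/C=C/CC(=O)OC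
F2 | step 5 | methyl (3E,5S,6S)-6-[(tert-butyldimethylsilyl)oxy]-5-hydroperoxydocos-3-enoate | CCCCCCCCCCCCCCCC[C@H](O[Si](C)(C)C(C)(C)C)[C@@H](OO)/C=C/CC(=O)OC
F3 | step 5 | methyl (3S,4E,6S)-6-[(tert-butyldimethylsilyl)oxy]-3-hydroperoxydocos-4-enoate | CCCCCCCCCCCCCCCC[C@H](O[Si](C)(C)C(C)(C)C)/C=C/[C@@H](OO)CC(=O)OC
F4 | step 5 | methyl (3S,4E,6S)-6-[(tert-butyldimethylsilyl)oxy]-3-[(2-methoxypropan-2-yl)peroxy]docos-4-enoate | CCCCCCCCCCCCCCCC[C@H](O[Si](C)(C)C(C)(C)C)/C=C/[C@@H](OOC(C)(C)OC)CC(=O)OC
F5 | step 8 | methyl 2-[(3S,6S)-6-hexadecyl-6-methoxy-3,6-dihydro-1,2-dioxin-3-yl]acetate | CCCCCCCCCCCCCCCC[C@@]1(OC)C=C[C@H](CC(=O)OC)OO1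
F6 | step 6 | methyl (3S,4E,6S)-6-[(2-methoxypropan-2-yl)oxy]-3-[(2-methoxypropan-2-yl)peroxy]docos-4-enoate | CCCCCCCCCCCCCCCC[C@H](OC(C)(C)OC)/C=C/[C@@H](OOC(C)(C)OC)CC(=O)OC
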